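**Plan**

- Retrosynthesis: remove the C1–C10 epoxide oxygen, the C8 ester and the C11=C13 methylene. Then cut the C5–C6 bond of the ten-membered ring together with the C12–O lactone bond, which gives an open-chain (Z)-alkenyl iodide / aldehyde / methyl ester. Cut the chain at C7–C11, C8–C9 and C3–C4.
- Enabling feature: C5 is the vinylic CH of the cis (Z) C4=C5 double bond and C6 is the lactone carbinol of the cyclodecadiene, so a C5 alkenyl-metal can add to a C6 aldehyde. The Z-C4=C5 and E-C1=C10 olefins pre-fold the chain, and the C12 ester sits 1,4 to C6, so the new alkoxide closes the five-membered lactone.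
- Forward order: chain (C3–C4 by carbocupration of propyne, C8–C9 by alkynylation, C7–C11 by epoxide opening), then ten-membered carbocycle and γ-lactone in one operation, then exocyclic methylene, C8 ester, and the C1–C10 epoxide last.
- Stereochemistry: Z-C4=C5 from syn-carbocupration; E-C1=C10 from E-selective SeO2 oxidation; C8 and C7 from Sharpless epoxidation and SN2 opening with inversion; C6 from substrate control in the ring closure; C1/C10 from peripheral peracid attack; side-chain centres from a second Sharpless epoxidation.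

Key step: step 13

Remark: carbons are labelled C1–C15 by germacrane numbering of the target (C6 lactone carbinol, C7 ring-fusion CH, C8 ester carbinol, C1/C10 epoxide carbons, C11/C12/C13 lactone α-carbon, carbonyl and methylene); plain numbers are compounds.

**Route**

Step 1
Reactants: 1 5-bromo-2-methylpent-2-ene; 2 propyne
Product: 5 (1Z)-1-iodo-2,6-dimethylhepta-1,5-diene, via Grignard reagent 3 (not isolated), via alkenylcopper 4 (not isolated)
Conditions: Mg, Et2O; CuBr·SMe2, Et2O/Me2S, −45 °C; 2, −25 °C; I2, −40 → 0 °C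
Reagents that add atoms: iodine, II
Why: Normant carbocupration adds the alkylcopper reagent syn across propyne (alkyl to the internal carbon, copper to the terminal carbon, cis to the new chain), and iodinolysis with retention gives the Z-alkenyl iodide, forming C3–C4 and fixing the Z-C4=C5 geometry.

Step 2
Reactants: 5 (1Z)-1-iodo-2,6-dimethylhepta-1,5-diene
Product: 6 (2E,6Z)-7-iodo-2,6-dimethylhepta-2,6-dien-1-ol
Conditions: SeO2 (cat.), tBuOOH, salicylic acid (cat.), CH2Cl2, 0 °C → rt
Reagents that add atoms: tert-butyl hydroperoxide, CC(C)(C)OO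
Why: SeO2 allylic oxidation (ene reaction then [2,3]-shift) should attack the E-methyl of the electron-rich gem-dimethyl alkene in preference to the iodine-deactivated alkene, which fixes the E geometry of the later C1=C10 bond.

Step 3
Reactants: 6 (2E,6Z)-7-iodo-2,6-dimethylhepta-2,6-dien-1-ol
Product: 7 (1Z,5E)-7-bromo-1-iodo-2,6-dimethylhepta-1,5-diene
Conditions: CBr4, PPh3, CH2Cl2, 0 °C
Reagents that add atoms: tetrabromomethane, BrC(Br)(Br)Br
Why: Appel bromination converts the primary allylic alcohol to the bromide under neutral conditions without allylic transposition.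

Step 4
Reactants: 7 (1Z,5E)-7-bromo-1-iodo-2,6-dimethylhepta-1,5-diene; 8 prop-2-yn-1-ol
Product: 9 (5E,9Z)-10-iodo-5,9-dimethyldeca-5,9-dien-2-yn-1-ol
Conditions: CuI (cat.), NaI (cat.), K2CO3, DMF, rt
Reagents that add atoms: none
Why: Copper-catalysed SN2 alkynylation of a primary allylic bromide by the copper acetylide forms C8–C9 at the unhindered CH2 terminus, and the alkenyl iodide should not couple at room temperature without palladium.

Step 5
Reactants: 9 (5E,9Z)-10-iodo-5,9-dimethyldeca-5,9-dien-2-yn-1-ol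
Product: 10 (2E,5E,9Z)-10-iodo-5,9-dimethyldeca-2,5,9-trien-1-ol
Conditions: NaAlH2(OCH2CH2OMe)2, THF, 0 °C; aq. work-up
Reagents that add atoms: none
Why: Alkoxide-directed trans-hydroalumination of the propargylic alcohol followed by protonolysis gives the E-allylic alcohol, while isolated alkenes and the alkenyl iodide should survive at 0 °C.

Step 6
Reactants: 10 (2E,5E,9Z)-10-iodo-5,9-dimethyldeca-2,5,9-trien-1-ol
Product: 11 [(2R,3R)-3-[(2E,6Z)-7-iodo-2,6-dimethylhepta-2,6-dien-1-yl]oxiran-2-yl]methanol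
Conditions: Ti(OiPr)4 (cat.), D-(−)-diethyl tartrate (cat.), tBuOOH, 4 Å molecular sieves, CH2Cl2, −20 °C
Reagents that add atoms: tert-butyl hydroperoxide, CC(C)(C)OO
Why: Katsuki–Sharpless asymmetric epoxidation acts only on the allylic alcohol, and the D-(−)-tartrate catalyst delivers oxygen to the face that gives the (2R,3R)-epoxide, which sets C8 and the pre-inversion configuration of C7.

Step 7
Reactants: 11 [(2R,3R)-3-[(2E,6Z)-7-iodo-2,6-dimethylhepta-2,6-dien-1-yl]oxiran-2-yl]methanol; 12 vinylmagnesium bromide (CH2=CHMgBr)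
Product: 13 (2S,3R,5E,9Z)-2-ethenyl-10-iodo-5,9-dimethyldeca-5,9-diene-1,3-diol
Conditions: 12 (excess), CuI (cat.), THF, −30 → −10 °C; aq. NH4Cl
Reagents that add atoms: none
Why: Copper-catalysed Grignard opening of a 2,3-epoxy alcohol proceeds by SN2 attack at C2 (here C7) with inversion, giving the 1,3-diol with the vinyl group anti to the C8 hydroxyl and so setting C7; catalytic copper at low temperature should spare the alkenyl iodide, and any 1,2-diol from attack at C8 is removable with NaIO4.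

Step 8
Reactants: 13 (2S,3R,5E,9Z)-2-ethenyl-10-iodo-5,9-dimethyldeca-5,9-diene-1,3-diol
Product: 14 (2S,3R,5E,9Z)-2-ethenyl-10-iodo-5,9-dimethyl-1,3-bis[(triethylsilyl)oxy]deca-5,9-diene
Conditions: TESCl, imidazole, DMF, 0 °C → rt
Reagents that add atoms: chlorotriethylsilane, CC[Si](CC)(CC)Cl
Why: Standard silylation protects both hydroxyls as triethylsilyl ethers, the primary one being removable later in the presence of the secondary one.

Step 9
Reactants: 14 (2S,3R,5E,9Z)-2-ethenyl-10-iodo-5,9-dimethyl-1,3-bis[(triethylsilyl)oxy]deca-5,9-diene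
Product: 16 (3S,4R,6E,10Z)-11-iodo-6,10-dimethyl-4-[(triethylsilyl)oxy]-3-{[(triethylsilyl)oxy]methyl}undeca-6,10-dien-1-ol, via alkylborane 15 (not isolated)
Conditions: 9-BBN, THF, 0 °C → rt; then aq. NaOH, H2O2, 0 °C
Reagents that add atoms: hydrogen peroxide, OO
Why: Anti-Markovnikov hydroboration with 9-BBN is far faster at the monosubstituted vinyl group than at the two trisubstituted alkenes, and oxidation gives the primary alcohol at C12.

Step 10
Reactants: 16 (3S,4R,6E,10Z)-11-iodo-6,10-dimethyl-4-[(triethylsilyl)oxy]-3-{[(triethylsilyl)oxy]methyl}undeca-6,10-dien-1-ol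
Product: 18 (3S,4R,6E,10Z)-11-iodo-6,10-dimethyl-4-[(triethylsilyl)oxy]-3-{[(triethylsilyl)oxy]methyl}undeca-6,10-dienoic acid, via aldehyde 17 (not isolated)
Conditions: TEMPO (cat.), PhI(OAc)2, MeCN/pH 7 buffer, 0 °C → rt
Reagents that add atoms: water, O
Why: Oxoammonium (TEMPO) oxidation takes the primary alcohol to the aldehyde and, through its hydrate, to the acid, and the buffered medium should spare the silyl ethers and alkenes.

Step 11
Reactants: 18 (3S,4R,6E,10Z)-11-iodo-6,10-dimethyl-4-[(triethylsilyl)oxy]-3-{[(triethylsilyl)oxy]methyl}undeca-6,10-dienoic acid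
Product: 19 methyl (3S,4R,6E,10Z)-11-iodo-6,10-dimethyl-4-[(triethylsilyl)oxy]-3-{[(triethylsilyl)oxy]methyl}undeca-6,10-dienoate
Conditions: TMSCHN2, MeOH/toluene, 0 °C
Reagents that add atoms: (trimethylsilyl)diazomethane, C[Si](C)(C)C=[N+]=[N-]
Why: Methyl esterification with the diazomethane surrogate is neutral and leaves silyl ethers and the alkenyl iodide intact.

Step 12
Reactants: 19 methyl (3S,4R,6E,10Z)-11-iodo-6,10-dimethyl-4-[(triethylsilyl)oxy]-3-{[(triethylsilyl)oxy]methyl}undeca-6,10-dienoate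
Product: 21 methyl (3R,4R,6E,10Z)-3-formyl-11-iodo-6,10-dimethyl-4-[(triethylsilyl)oxy]undeca-6,10-dienoate, via primary alcohol 20 (not isolated)
Conditions: (COCl)2, DMSO, CH2Cl2, −78 → −40 °C; Et3N, −78 → 0 °C
Reagents that add atoms: none
Why: Under Swern conditions a primary triethylsilyl ether is cleaved and oxidised in one pot while the secondary one is retained, and the low temperature should keep the C7 stereocentre intact (its descriptor changes only through CIP priorities).

Step 13
Reactants: 21 methyl (3R,4R,6E,10Z)-3-formyl-11-iodo-6,10-dimethyl-4-[(triethylsilyl)oxy]undeca-6,10-dienoate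
Product: 23 (3aS,4R,6E,10Z,11aR)-6,10-dimethyl-4-[(triethylsilyl)oxy]-3a,4,5,8,9,11a-hexahydrocyclodeca[b]furan-2(3H)-one, via hydroxy ester 22 (not isolated)
Conditions: CrCl2 (excess), NiCl2 (cat.), DMSO, rt, slow addition of 21 (final 0.003 M); then PPTS (cat.), CH2Cl2, rt
Reagents that add atoms: none
Why: Intramolecular Nozaki–Hiyama–Kishi reaction: zerovalent nickel (formed from NiCl2 by CrCl2) inserts into the C5–I bond, the alkenyl group passes to trivalent chromium with retention of the Z geometry, and this weakly basic nucleophile adds to the C6 aldehyde in the presence of the ester and silyl ether. The closest known reaction type is the NiCl2/CrCl2-mediated alkenyl iodide–aldehyde macrocyclisation used to close nine- to twelve-membered carbocycles. The ten-membered carbocycle closes in a 10-exo-trig mode at the aldehyde carbon (the cis C4=C5 and E C1=C10 olefins hold C5 within reach of C6), and the resulting C6 alkoxide then closes the lactone by 5-exo-trig acyl substitution at the C12 ester. The new C6 stereocentre is controlled by C7 and C8: attack anti to the C7–C8 bond (Felkin–Anh) and 1,3-anti induction from the C8 silyloxy group reinforce each other in this α,β-anti aldehyde and both lead to the 6R carbinol, which is also the epimer whose lactone is trans-fused. The step needs intramolecular over intermolecular coupling, which slow addition into dilute excess CrCl2 should secure, and retention of the C4=C5 geometry, which 2,2-disubstituted alkenylchromium species provide.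

Step 14
Reactants: 23 (3aS,4R,6E,10Z,11aR)-6,10-dimethyl-4-[(triethylsilyl)oxy]-3a,4,5,8,9,11a-hexahydrocyclodeca[b]furan-2(3H)-one; 24 N,N-dimethylmethaniminium iodide (Eschenmoser's salt)
Product: 26 (3aS,4R,6E,10Z,11aR)-3-[(dimethylamino)methyl]-6,10-dimethyl-4-[(triethylsilyl)oxy]-3a,4,5,8,9,11a-hexahydrocyclodeca[b]furan-2(3H)-one (C3 epimers), via lithium enolate 25 (not isolated)
Conditions: LiN(iPr)2, THF, −78 °C; 24, −78 → 0 °C
Reagents that add atoms: none
Why: Mannich alkylation of the kinetic lactone enolate with the iminium salt installs C13 at C11, and the configuration of the new centre is irrelevant because it becomes sp2 in the next step.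

Step 15
Reactants: 26 (3aS,4R,6E,10Z,11aR)-3-[(dimethylamino)methyl]-6,10-dimethyl-4-[(triethylsilyl)oxy]-3a,4,5,8,9,11a-hexahydrocyclodeca[b]furan-2(3H)-one (C3 epimers)
Product: 28 (3aS,4R,6E,10Z,11aR)-6,10-dimethyl-3-methylidene-4-[(triethylsilyl)oxy]-3a,4,5,8,9,11a-hexahydrocyclodeca[b]furan-2(3H)-one, via ammonium iodide 27 (not isolated)
Conditions: MeI, MeOH, rt; then aq. NaHCO3/EtOAc, rt
Reagents that add atoms: none
Why: Quaternisation followed by mild base-induced β-elimination of trimethylamine is the standard way to the α-methylene-γ-lactone.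

Step 16
Reactants: 28 (3aS,4R,6E,10Z,11aR)-6,10-dimethyl-3-methylidene-4-[(triethylsilyl)oxy]-3a,4,5,8,9,11a-hexahydrocyclodeca[b]furan-2(3H)-one
Product: 29 (3aR,4R,6E,10Z,11aR)-4-hydroxy-6,10-dimethyl-3-methylidene-3a,4,5,8,9,11a-hexahydrocyclodeca[b]furan-2(3H)-one
Conditions: HF·pyridine, pyridine/THF, 0 °C
Reagents that add atoms: none
Why: Buffered fluoride cleavage of the secondary triethylsilyl ether is compatible with the Michael-acceptor lactone and the diene (the 3a descriptor changes only through CIP priorities).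

Step 17
Reactants: 30 angelic acid [(2Z)-2-methylbut-2-enoic acid]
Product: 31 (2Z)-2-methylbut-2-en-1-ol
Conditions: LiAlH4, Et2O, 0 °C
Reagents that add atoms: none
Why: Hydride reduction of the acid at low temperature should give angelyl alcohol without Z → E isomerisation.

Step 18
Reactants: 31 (2Z)-2-methylbut-2-en-1-ol
Product: 32 [(2R,3S)-2,3-dimethyloxiran-2-yl]methanol
Conditions: Ti(OiPr)4 (cat.), D-(−)-diethyl tartrate (cat.), tBuOOH, 4 Å molecular sieves, CH2Cl2, −20 °C
Reagents that add atoms: tert-butyl hydroperoxide, CC(C)(C)OO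
Why: Katsuki–Sharpless epoxidation with the D-(−)-tartrate catalyst sets both side-chain centres, and stereospecific syn delivery keeps the CH2OH and C3 methyl groups cis.

Step 19
Reactants: 32 [(2R,3S)-2,3-dimethyloxiran-2-yl]methanol
Product: 33 (2S,3S)-2,3-dimethyloxirane-2-carboxylic acid
Conditions: RuCl3 (cat.), NaIO4, CCl4/MeCN/H2O, rt
Reagents that add atoms: water, O
Why: Catalytic RuO4 oxidation takes the primary epoxy alcohol to the glycidic acid without opening the epoxide (the C2 descriptor changes only through CIP priorities).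

Step 20
Reactants: 29 (3aR,4R,6E,10Z,11aR)-4-hydroxy-6,10-dimethyl-3-methylidene-3a,4,5,8,9,11a-hexahydrocyclodeca[b]furan-2(3H)-one; 33 (2S,3S)-2,3-dimethyloxirane-2-carboxylic acid
Product: 35 (3aR,4R,6E,10Z,11aR)-6,10-dimethyl-3-methylidene-2-oxo-2,3,3a,4,5,8,9,11a-octahydrocyclodeca[b]furan-4-yl (2S,3S)-2,3-dimethyloxirane-2-carboxylate, via mixed anhydride 34 (not isolated)
Conditions: 2,4,6-Cl3C6H2COCl, Et3N, THF, rt; then 29, DMAP, toluene, rt
Reagents that add atoms: none
Why: Yamaguchi esterification through the mixed anhydride acylates the hindered secondary C8 hydroxyl with retention, and the acid has no α-hydrogen so it cannot epimerise.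

Step 21
Reactants: 35 (3aR,4R,6E,10Z,11aR)-6,10-dimethyl-3-methylidene-2-oxo-2,3,3a,4,5,8,9,11a-octahydrocyclodeca[b]furan-4-yl (2S,3S)-2,3-dimethyloxirane-2-carboxylate
Product: 36 (1R,6R,7R,8R,10R)-1,10-epoxy-8-{[(2S,3S)-2,3-dimethyloxirane-2-carbonyl]oxy}germacra-4Z,11(13)-dien-12,6-olide (target)
Conditions: mCPBA (1 equiv), NaHCO3, CH2Cl2, 0 °C
Reagents that add atoms: 3-chloroperbenzoic acid, OOC(=O)c1cccc(Cl)c1
Why: Prilezhaev epoxidation should select the electron-rich C1=C10 alkene (C4=C5 is deactivated by the allylic lactone oxygen, C11=C13 by conjugation), and attack on the outer face of the E-alkene in the conformer with the C10 methyl on the β face gives the (1R,10R)-epoxide; buffering suppresses acid-induced transannular cyclisation.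

**Compound list**

1 | 5-bromo-2-methylpent-2-ene | CC(C)=CCCBr | starting material
2 | propyne | CC#C | starting material
3 | (4-methylpent-3-en-1-yl)magnesium bromide (not isolated) | CC(C)=CCC[Mg]Br | intermediate
4 | [(1Z)-2,6-dimethylhepta-1,5-dien-1-yl]copper (not isolated) | [Cu]/C=C(/C)CCC=C(C)C | intermediate
5 | (1Z)-1-iodo-2,6-dimethylhepta-1,5-diene | I/C=C(/C)CCC=C(C)C | intermediate
6 | (2E,6Z)-7-iodo-2,6-dimethylhepta-2,6-dien-1-ol | OC/C(C)=C/CC/C(C)=C\I | intermediate
7 | (1Z,5E)-7-bromo-1-iodo-2,6-dimethylhepta-1,5-diene | BrC/C(C)=C/CC/C(C)=C\I | intermediate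
8 | prop-2-yn-1-ol | OCC#C | starting material
9 | (5E,9Z)-10-iodo-5,9-dimethyldeca-5,9-dien-2-yn-1-ol | OCC#CC/C(C)=C/CC/C(C)=C\I | intermediate
10 | (2E,5E,9Z)-10-iodo-5,9-dimethyldeca-2,5,9-trien-1-ol | OC/C=C/C/C(C)=C/CC/C(C)=C\I | intermediate
11 | [(2R,3R)-3-[(2E,6Z)-7-iodo-2,6-dimethylhepta-2,6-dien-1-yl]oxiran-2-yl]methanol | OC[C@H]1O[C@@H]1C/C(C)=C/CC/C(C)=C\I | intermediate
12 | vinylmagnesium bromide (CH2=CHMgBr) | C=C[Mg]Br | starting material
13 | (2S,3R,5E,9Z)-2-ethenyl-10-iodo-5,9-dimethyldeca-5,9-diene-1,3-diol | OC[C@H](C=C)[C@H](O)C/C(C)=C/CC/C(C)=C\I | intermediate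
14 | (2S,3R,5E,9Z)-2-ethenyl-10-iodo-5,9-dimethyl-1,3-bis[(triethylsilyl)oxy]deca-5,9-diene | CC[Si](CC)(CC)OC[C@H](C=C)[C@H](O[Si](CC)(CC)CC)C/C(C)=C/CC/C(C)=C\I | intermediate
15 | 9-[(3S,4R,6E,10Z)-11-iodo-6,10-dimethyl-4-[(triethylsilyl)oxy]-3-{[(triethylsilyl)oxy]methyl}undeca-6,10-dien-1-yl]-9-borabicyclo[3.3.1]nonane (not isolated) | CC[Si](CC)(CC)OC[C@H](CCB1C2CCCC1CCC2)[C@H](O[Si](CC)(CC)CC)C/C(C)=C/CC/C(C)=C\I | intermediate
16 | (3S,4R,6E,10Z)-11-iodo-6,10-dimethyl-4-[(triethylsilyl)oxy]-3-{[(triethylsilyl)oxy]methyl}undeca-6,10-dien-1-ol | CC[Si](CC)(CC)OC[C@H](CCO)[C@H](O[Si](CC)(CC)CC)C/C(C)=C/CC/C(C)=C\I | intermediate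
17 | (3S,4R,6E,10Z)-11-iodo-6,10-dimethyl-4-[(triethylsilyl)oxy]-3-{[(triethylsilyl)oxy]methyl}undeca-6,10-dienal (not isolated) | CC[Si](CC)(CC)OC[C@H](CC=O)[C@H](O[Si](CC)(CC)CC)C/C(C)=C/CC/C(C)=C\I | intermediate
18 | (3S,4R,6E,10Z)-11-iodo-6,10-dimethyl-4-[(triethylsilyl)oxy]-3-{[(triethylsilyl)oxy]methyl}undeca-6,10-dienoic acid | CC[Si](CC)(CC)OC[C@H](CC(O)=O)[C@H](O[Si](CC)(CC)CC)C/C(C)=C/CC/C(C)=C\I | intermediate
19 | methyl (3S,4R,6E,10Z)-11-iodo-6,10-dimethyl-4-[(triethylsilyl)oxy]-3-{[(triethylsilyl)oxy]methyl}undeca-6,10-dienoate | CC[Si](CC)(CC)OC[C@H](CC(=O)OC)[C@H](O[Si](CC)(CC)CC)C/C(C)=C/CC/C(C)=C\I | intermediate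
20 | methyl (3S,4R,6E,10Z)-3-(hydroxymethyl)-11-iodo-6,10-dimethyl-4-[(triethylsilyl)oxy]undeca-6,10-dienoate (not isolated) | OC[C@H](CC(=O)OC)[C@H](O[Si](CC)(CC)CC)C/C(C)=C/CC/C(C)=C\I | intermediate
21 | methyl (3R,4R,6E,10Z)-3-formyl-11-iodo-6,10-dimethyl-4-[(triethylsilyl)oxy]undeca-6,10-dienoate | O=C[C@H](CC(=O)OC)[C@H](O[Si](CC)(CC)CC)C/C(C)=C/CC/C(C)=C\I | intermediate
22 | methyl 2-[(1S,2R,3Z,7E,10R)-2-hydroxy-4,8-dimethyl-10-[(triethylsilyl)oxy]cyclodeca-3,7-dien-1-yl]acetate (not isolated) | COC(=O)C[C@H]1[C@H](O)/C=C(/C)CC/C=C(\C)C[C@H]1O[Si](CC)(CC)CC | intermediate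
23 | (3aS,4R,6E,10Z,11aR)-6,10-dimethyl-4-[(triethylsilyl)oxy]-3a,4,5,8,9,11a-hexahydrocyclodeca[b]furan-2(3H)-one | C1C(=O)O[C@@H]2/C=C(/C)CC/C=C(\C)C[C@@H](O[Si](CC)(CC)CC)[C@@H]12 | intermediate
24 | N,N-dimethylmethaniminium iodide (Eschenmoser's salt) | C=[N+](C)C.[I-] | starting material
25 | lithium enolate of 23 (not isolated) | C1=C([O-])O[C@@H]2/C=C(/C)CC/C=C(\C)C[C@@H](O[Si](CC)(CC)CC)[C@@H]12.[Li+] | intermediate
26 | (3aS,4R,6E,10Z,11aR)-3-[(dimethylamino)methyl]-6,10-dimethyl-4-[(triethylsilyl)oxy]-3a,4,5,8,9,11a-hexahydrocyclodeca[b]furan-2(3H)-one (C3 epimers) | CN(C)CC1C(=O)O[C@@H]2/C=C(/C)CC/C=C(\C)C[C@@H](O[Si](CC)(CC)CC)[C@@H]12 | intermediate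
27 | trimethylammoniomethyl lactone iodide from 26 (not isolated) | C[N+](C)(C)CC1C(=O)O[C@@H]2/C=C(/C)CC/C=C(\C)C[C@@H](O[Si](CC)(CC)CC)[C@@H]12.[I-] | intermediate
28 | (3aS,4R,6E,10Z,11aR)-6,10-dimethyl-3-methylidene-4-[(triethylsilyl)oxy]-3a,4,5,8,9,11a-hexahydrocyclodeca[b]furan-2(3H)-one | C=C1C(=O)O[C@@H]2/C=C(/C)CC/C=C(\C)C[C@@H](O[Si](CC)(CC)CC)[C@@H]12 | intermediate
29 | (3aR,4R,6E,10Z,11aR)-4-hydroxy-6,10-dimethyl-3-methylidene-3a,4,5,8,9,11a-hexahydrocyclodeca[b]furan-2(3H)-one | C=C1C(=O)O[C@@H]2/C=C(/C)CC/C=C(\C)C[C@@H](O)[C@@H]12 | intermediate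
30 | angelic acid [(2Z)-2-methylbut-2-enoic acid] | C/C=C(/C)C(=O)O | starting material
31 | (2Z)-2-methylbut-2-en-1-ol | C/C=C(/C)CO | intermediate
32 | [(2R,3S)-2,3-dimethyloxiran-2-yl]methanol | OC[C@@]1(C)O[C@H]1C | intermediate
33 | (2S,3S)-2,3-dimethyloxirane-2-carboxylic acid | OC(=O)[C@@]1(C)O[C@H]1C | intermediate
34 | (2S,3S)-2,3-dimethyloxirane-2-carboxylic 2,4,6-trichlorobenzoic anhydride (not isolated) | O=C(OC(=O)[C@@]1(C)O[C@H]1C)c1c(Cl)cc(Cl)cc1Cl | intermediate
35 | (3aR,4R,6E,10Z,11aR)-6,10-dimethyl-3-methylidene-2-oxo-2,3,3a,4,5,8,9,11a-octahydrocyclodeca[b]furan-4-yl (2S,3S)-2,3-dimethyloxirane-2-carboxylate | C=C1C(=O)O[C@@H]2/C=C(/C)CC/C=C(\C)C[C@@H](OC(=O)[C@@]3(C)O[C@H]3C)[C@@H]12 | intermediate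
36 | (1R,6R,7R,8R,10R)-1,10-epoxy-8-{[(2S,3S)-2,3-dimethyloxirane-2-carbonyl]oxy}germacra-4Z,11(13)-dien-12,6-olide | C=C1C(=O)O[C@@H]2/C=C(/C)CC[C@H]3O[C@]3(C)C[C@@H](OC(=O)[C@@]3(C)O[C@H]3C)[C@@H]12 | target

**Count and risks**

Total step count: 21. Longest linear sequence: 18 (steps 1–16, 20, 21); steps 17–19 make the side-chain acid.

Steps most likely to fail:

1. Step 13. The alkenylchromium may add to the other face of the aldehyde (giving the C6 epimer and from it the cis-fused lactone), and intermolecular coupling may compete with ring closure. Fallback: set C6 by reagent-controlled reduction instead of by the addition. Setting out from 21, the same ring closure is worked up without acid so that the open hydroxy esters are kept. Both C6 epimers are oxidised with Dess–Martin periodinane to a single enone, methyl 2-[(1R,3Z,7E,10R)-4,8-dimethyl-2-oxo-10-[(triethylsilyl)oxy]cyclodeca-3,7-dien-1-yl]acetate F1. Corey–Bakshi–Shibata reduction with the (R)-methyl oxazaborolidine and BH3·SMe2 (alkenyl branch as the large group) should then give the 6R hydroxy ester 22, which lactonises with PPTS and comes back to the route at 23.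

2. Step 21. The peracid may be delivered to the inner face of the C1=C10 alkene or to C4=C5, and acid may trigger transannular cyclisation of the epoxide. Fallback: replace substrate-controlled peracid delivery by catalyst-controlled oxygen transfer. Setting out from 35, Shi asymmetric epoxidation (D-fructose-derived ketone, KHSO5, K2CO3 buffer, MeCN/dimethoxymethane/H2O, 0 °C) selects E-trisubstituted alkenes and, by its spiro transition-state model, the (R,R) face. It comes back directly at 36 and makes no new compound (entry F0).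

3. Step 2. Allylic oxidation may also occur at the positions flanking the iodoalkene, and over-oxidation to the enal may erode the material. Fallback: move the oxidation to a stage with a single alkene. Setting out from 1, SeO2/tBuOOH oxidation gives (2E)-5-bromo-2-methylpent-2-en-1-ol F2, and TBSCl/imidazole gives {[(2E)-5-bromo-2-methylpent-2-en-1-yl]oxy}(tert-butyl)dimethylsilane F3. Mg gives the Grignard reagent [(3E)-5-{[tert-butyl(dimethyl)silyl]oxy}-4-methylpent-3-en-1-yl]magnesium bromide F4. CuBr·SMe2 and propyne give the alkenylcopper [(1Z,5E)-7-{[tert-butyl(dimethyl)silyl]oxy}-2,6-dimethylhepta-1,5-dien-1-yl]copper F5. I2 gives tert-butyl{[(2E,6Z)-7-iodo-2,6-dimethylhepta-2,6-dien-1-yl]oxy}dimethylsilane F6, and Bu4NF brings the route back at 6.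

Further compounds
F1 | step 13 | methyl 2-[(1R,3Z,7E,10R)-4,8-dimethyl-2-oxo-10-[(triethylsilyl)oxy]cyclodeca-3,7-dien-1-yl]acetate | COC(=O)C[C@H]1C(=O)/C=C(/C)CC/C=C(\C)C[C@H]1O[Si](CC)(CC)CC
F0 | step 21 | none | none
F2 | step 2 | (2E)-5-bromo-2-methylpent-2-en-1-ol | OC/C(C)=C/CCBr
F3 | step 2 | {[(2E)-5-bromo-2-methylpent-2-en-1-yl]oxy}(tert-butyl)dimethylsilane | CC(C)(C)[Si](C)(C)OC/C(C)=C/CCBr
F4 | step 2 | [(3E)-5-{[tert-butyl(dimethyl)silyl]oxy}-4-methylpent-3-en-1-yl]magnesium bromide | CC(C)(C)[Si](C)(C)OC/C(C)=C/CC[Mg]Br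
F5 | step 2 | [(1Z,5E)-7-{[tert-butyl(dimethyl)silyl]oxy}-2,6-dimethylhepta-1,5-dien-1-yl]copper | CC(C)(C)[Si](C)(C)OC/C(C)=C/CC/C(C)=C\[Cu]
F6 | step 2 | tert-butyl{[(2E,6Z)-7-iodo-2,6-dimethylhepta-2,6-dien-1-yl]oxy}dimethylsilane | CC(C)(C)[Si](C)(C)OC/C(C)=C/CC/C(C)=C\I
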